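## Retrosynthetic overview

- Labels: ring A carbons are C-a (CH bearing the CH2 linker), C-b (CH bearing isopropenyl), C-c and C-d (CH2), C-e (C–CH3) and C-f (CH), with C-e and C-f the oxirane carbons; the linker is C-y (CH2 on C-a) and C-x (the C(=CH2) on ring B); ring B carbons are C-p (CH on C-x), C-q (C(OH)CH3) and C-r (CHBr). The strategy rests on ring A being (S)-limonene with a substituent on its ring CH2 (C-a), whose C-e=C-f alkene (the later epoxide) can be cut and re-formed.
- The epoxide is made last, after desilylation, by Shi epoxidation of C-e=C-f on the face syn to C-y; C-e=C-f and ring A come from ring-closing metathesis of an acyclic tetraene (vinyl on C-a, 2-propenyl terminus at C-e).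
- The tetraene comes from (S)-limonene by ring scission to the keto aldehyde, masking of the aldehyde as its SAMP hydrazone, ketone methylenation, auxiliary-controlled alkylation at C-a (C-a–C-y bond) with the ring B allylic bromide, hydrazone hydrolysis and aldehyde methylenation.
- Ring B is not formed in the route: (R)-cyclohex-3-ene-1-carboxylic acid gives iodolactone, cis-epoxide, diaxial tosylate opening, ketone, bromide with inversion, methyl addition anti to Br (cis-bromohydrin), and the ester becomes the 2-substituted allyl bromide.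
- Order of rings: ring B carried from the start, ring A closed in step 17, oxirane closed in step 19.

Key step: step 17

Remark: (R)-cyclohex-3-ene-1-carboxylic acid 8 is assumed to be commercially available as the single enantiomer.
Remark: the facial sense of the SAMP alkylation and of the D-fructose-derived ketone is assigned by analogy with simple aldehyde hydrazones and 1-substituted cyclohexenes.

## Route

Step 1
Reactants: 1 (S)-(−)-limonene
Product: 2 (4S)-limonene 1,2-oxide (mixture of the two epoxide diastereomers)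
Conditions: mCPBA (1.0 equiv), CH2Cl2, 0 °C
Reagents that add atoms: 3-chloroperoxybenzoic acid, OOC(=O)c1cccc(Cl)c1
Why: Prilezhaev epoxidation, in which the trisubstituted ring alkene is more electron-rich than the isopropenyl group and should react first; the diastereomer ratio is irrelevant because both epoxide carbons are cleaved next.

Step 2
Reactants: 2 (4S)-limonene 1,2-oxide
Product: 4 (3S)-6-oxo-3-(prop-1-en-2-yl)heptanal, via trans-diaxial diol 3 (not isolated)
Conditions: H5IO6, THF/H2O, 0 °C to rt
Reagents that add atoms: water, O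
Why: Acid-catalysed epoxide hydrolysis followed in the same flask by Malaprade glycol cleavage opens the limonene ring between C-e and C-f and leaves C-b untouched.

Step 3
Reactants: 4 (3S)-6-oxo-3-(prop-1-en-2-yl)heptanal; 5 SAMP, (S)-1-amino-2-(methoxymethyl)pyrrolidine
Product: 6 (2S)-2-(methoxymethyl)-N-[(1E,3S)-6-oxo-3-(prop-1-en-2-yl)heptylidene]pyrrolidin-1-amine
Conditions: 5 (1.0 equiv), CH2Cl2, MgSO4, 0 °C
Reagents that add atoms: none
Why: Hydrazone condensation, which at 0 °C should take place at the aldehyde much faster than at the methyl ketone, so the aldehyde is masked and the auxiliary installed in one operation.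

Step 4
Reactants: 6 keto hydrazone
Product: 7 (2S)-2-(methoxymethyl)-N-[(1E,3S)-6-methyl-3-(prop-1-en-2-yl)hept-6-enylidene]pyrrolidin-1-amine
Conditions: Ph3PCH3Br, KOtBu, THF, 0 °C to rt
Reagents that add atoms: methyltriphenylphosphonium bromide (as its ylide), C[P+](c1ccccc1)(c1ccccc1)c1ccccc1.[Br-]
Why: Wittig methylenation of the methyl ketone builds the 2-propenyl terminus at C-e, while the aldehyde hydrazone is inert to the ylide.

Step 5
Reactants: 8 (R)-cyclohex-3-ene-1-carboxylic acid
Product: 9 (1R,4R,5R)-4-iodo-6-oxabicyclo[3.2.1]octan-7-one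
Conditions: I2, KI, NaHCO3, H2O/CH2Cl2, rt, dark
Reagents that add atoms: iodine, II
Why: Iodolactonisation, in which the carboxylate opens the iodonium ion anti at C-r, so the lactone oxygen at C-r is cis to the carboxyl carbon and the iodine at C-q is trans to it.

Step 6
Reactants: 9 iodolactone
Product: 11 ethyl (1R,3R,6S)-7-oxabicyclo[4.1.0]heptane-3-carboxylate, via iodohydrin ester alkoxide 10 (not isolated)
Conditions: NaOEt, EtOH, 0 °C to rt
Reagents that add atoms: sodium ethoxide, CC[O-].[Na+]
Why: Ethanolysis of the lactone frees the C-r alkoxide, which displaces the anti iodide at C-q (intramolecular Williamson closure) to give the epoxide cis to the ester.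

Step 7
Reactants: 11 cis-epoxy ester
Product: 12 ethyl (1R,3S,4S)-4-hydroxy-3-[(4-methylbenzenesulfonyl)oxy]cyclohexane-1-carboxylate
Conditions: anhydrous TsOH, CH2Cl2, 0 °C to rt
Reagents that add atoms: p-toluenesulfonic acid, Cc1ccc(cc1)S(=O)(=O)O
Why: Acid-mediated epoxide opening by the sulfonate under the Fürst–Plattner rule, where trans-diaxial opening with the ester equatorial should place the tosylate at C-r (axial, trans to the ester) and the hydroxyl at C-q.

Step 8
Reactants: 12 hydroxy tosylate
Product: 13 ethyl (1R,3S)-3-[(4-methylbenzenesulfonyl)oxy]-4-oxocyclohexane-1-carboxylate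
Conditions: Dess–Martin periodinane, CH2Cl2, rt
Reagents that add atoms: none
Why: Dess–Martin oxidation of the secondary alcohol under neutral conditions makes C-q a ketone without epimerising the sulfonyloxy carbon C-r.

Step 9
Reactants: 13 keto tosylate
Product: 14 ethyl (1R,3R)-3-bromo-4-oxocyclohexane-1-carboxylate
Conditions: LiBr (1.05 equiv), acetone, 0 °C, stopped at full conversion
Reagents that add atoms: lithium bromide, [Li+].[Br-]
Why: Bimolecular nucleophilic displacement alpha to the ketone (Finkelstein type) with inversion, in which the axial sulfonate lies parallel to the carbonyl π system and should be displaced readily, giving the equatorial bromide cis to the ester; that bromide is poorly aligned for further exchange.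

Step 10
Reactants: 14 cis-bromo ketone
Product: 15 ethyl (1R,3R,4S)-3-bromo-4-hydroxy-4-methylcyclohexane-1-carboxylate
Conditions: MeMgBr (1.1 equiv), Et2O/CH2Cl2, −78 °C, quenched cold with aqueous NH4Cl
Reagents that add atoms: methylmagnesium bromide, C[Mg]Br
Why: Grignard addition to an α-bromo ketone, in which methyl should enter anti to the C–Br bond (polar Felkin–Anh control, the same product from either chair), setting C-q with OH cis to Br; at −78 °C the ketone reacts far faster than the ester.

Step 11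
Reactants: 15 bromohydrin ester
Product: 16 ethyl (1R,3R,4S)-3-bromo-4-methyl-4-(triethylsilyloxy)cyclohexane-1-carboxylate
Conditions: Et3SiOTf, 2,6-lutidine, CH2Cl2, −78 to 0 °C
Reagents that add atoms: triethylsilyl trifluoromethanesulfonate, CC[Si](CC)(CC)OS(=O)(=O)C(F)(F)F
Why: Silylation of the tertiary alcohol with a silyl triflate removes the acidic proton before the organometallic and azaenolate steps.

Step 12
Reactants: 16 silyl ether ester
Product: 18 {2-[(1R,3R,4S)-3-bromo-4-methyl-4-(triethylsilyloxy)cyclohexyl]prop-2-en-1-yl}trimethylsilane, via bis(silylmethyl) carbinol 17 (not isolated)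
Conditions: Me3SiCH2MgCl (4 equiv), anhydrous CeCl3, THF, −78 °C to rt; then silica gel, CH2Cl2, rt
Reagents that add atoms: (trimethylsilyl)methylmagnesium chloride, C[Si](C)(C)C[Mg]Cl
Why: Double addition of the non-basic organocerium reagent to the ester (C-p is not epimerised) gives a bis(β-silyl) carbinol that undergoes Peterson elimination on silica to the 2-substituted allylsilane.

Step 13
Reactants: 18 allylsilane
Product: 19 (1R,3R,4S)-3-bromo-1-(3-bromoprop-1-en-2-yl)-4-methyl-4-(triethylsilyloxy)cyclohexane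
Conditions: NBS, CH2Cl2, −78 °C
Reagents that add atoms: N-bromosuccinimide, BrN1C(=O)CCC1=O
Why: Electrophilic bromodesilylation of an allylsilane with allylic transposition, in which bromine adds to the CH2 terminus and loss of silicon from the β-silyl cation regenerates the 1,1-disubstituted alkene next to the new CH2Br.

Step 14
Reactants: 7 SAMP hydrazone; 19 allylic bromide
Product: 21 (2S)-N-[(1E,2R,3S)-2-{2-[(1R,3R,4S)-3-bromo-4-methyl-4-(triethylsilyloxy)cyclohexyl]prop-2-en-1-yl}-6-methyl-3-(prop-1-en-2-yl)hept-6-enylidene]-2-(methoxymethyl)pyrrolidin-1-amine, via lithium azaenolate 20 (not isolated)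
Conditions: LiN(iPr)2, THF, 0 °C; then −100 °C, 19, slowly to rt
Reagents that add atoms: none
Why: SAMP hydrazone alkylation, in which the chelated E(C=C),Z(C–N) azaenolate is attacked at the primary allylic bromide (the ring bromide is inert) from the face that gives (S)-2-methylalkanals with simple halides; here that is (R) at C-a, the configuration that becomes trans to the isopropenyl group on ring A.

Step 15
Reactants: 21 alkylated hydrazone
Product: 22 (2R,3S)-2-{2-[(1R,3R,4S)-3-bromo-4-methyl-4-(triethylsilyloxy)cyclohexyl]prop-2-en-1-yl}-6-methyl-3-(prop-1-en-2-yl)hept-6-enal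
Conditions: CuCl2·2H2O, THF/aqueous pH 7 phosphate buffer, 0 °C to rt
Reagents that add atoms: water, O
Why: Copper-assisted hydrazone hydrolysis at neutral pH frees the aldehyde without ozone, so the alkenes, the silyl ether and the α-stereocentre C-a should survive.

Step 16
Reactants: 22 aldehyde
Product: 23 (3S,4S)-3-{2-[(1R,3R,4S)-3-bromo-4-methyl-4-(triethylsilyloxy)cyclohexyl]prop-2-en-1-yl}-7-methyl-4-(prop-1-en-2-yl)octa-1,7-diene
Conditions: Ph3PCH3Br, KN(SiMe3)2, THF, −78 to 0 °C
Reagents that add atoms: methyltriphenylphosphonium bromide (as its ylide), C[P+](c1ccccc1)(c1ccccc1)c1ccccc1.[Br-]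
Why: Wittig methylenation of the aldehyde at low temperature, fast enough to outrun epimerisation at C-a, installs the vinyl group on C-a.

Step 17
Reactants: 23 acyclic tetraene
Product: 24 (3S,4S)-3-{2-[(1R,3R,4S)-3-bromo-4-methyl-4-(triethylsilyloxy)cyclohexyl]prop-2-en-1-yl}-1-methyl-4-(prop-1-en-2-yl)cyclohex-1-ene
Conditions: second-generation Grubbs catalyst (H2IMes)(PCy3)Cl2Ru=CHPh (5 mol %), CH2Cl2 (0.005 M), 40 °C
Reagents that add atoms: none
Why: Ring-closing olefin metathesis: the ruthenium benzylidene exchanges onto the only monosubstituted alkene (the vinyl group on C-a), the new alkylidene adds across the C-e methylidene in a [2+2] step, and cycloreversion of the ruthenacyclobutane expels ethylene and leaves the C-e=C-f double bond. The closest known reaction type is closure of 1,7-dienes that pair a monosubstituted with a 1,1-disubstituted alkene to give 1-methylcyclohexenes. Ring A closes as a six-membered carbocycle by joining C-f to C-e at the two chain termini. No stereocentre is created; C-a and C-b are carried in unchanged and end up trans on the new ring. The selectivity needed is site selectivity among four alkenes: loading is fast only at the vinyl group, closure from there onto the isopropenyl group or the C-x methylene would give cyclobutenes, and any pairing of two 1,1-disubstituted alkenes would need the slow loading on a hindered alkene and would form a tetrasubstituted five- or seven-membered alkene. High dilution should keep the vinyl group from intermolecular homodimerisation.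

Step 18
Reactants: 24 silyl ether
Product: 25 (3S,4S)-3-{2-[(1R,3R,4S)-3-bromo-4-hydroxy-4-methylcyclohexyl]prop-2-en-1-yl}-1-methyl-4-(prop-1-en-2-yl)cyclohex-1-ene
Conditions: HF·pyridine, pyridine, THF, 0 °C to rt
Reagents that add atoms: none
Why: Fluoride-driven desilylation under buffered, non-basic conditions frees the tertiary alcohol without exposing the cis-bromohydrin to base or the alkenes to strong acid.

Step 19
Reactants: 25 triene bromohydrin
Product: 26 CNP0213097.1, (1S,2R,4R)-2-bromo-1-methyl-4-{3-[(1R,2R,3S,6S)-6-methyl-3-(prop-1-en-2-yl)-7-oxabicyclo[4.1.0]heptan-2-yl]prop-1-en-2-yl}cyclohexan-1-ol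
Conditions: D-fructose-derived ketone 1,2:4,5-di-O-isopropylidene-β-D-erythro-2,3-hexodiulo-2,6-pyranose (0.3 equiv), KHSO5 (as 2KHSO5·KHSO4·K2SO4), K2CO3, Bu4NHSO4, MeCN/CH2(OMe)2/aqueous Na2B4O7 buffer, 0 °C
Reagents that add atoms: potassium peroxymonosulfate, [K+].[O-]S(=O)(=O)OO
Why: Shi epoxidation, in which the chiral dioxirane should react at the trisubstituted C-e=C-f alkene in preference to the two 1,1-disubstituted alkenes and, through its spiro transition state (the sense that gives (R,R)-epoxides from 1-substituted cyclohexenes), deliver oxygen to the face syn to C-y and anti to the isopropenyl group, setting C-e and C-f.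

## Compound list

1 | (S)-(−)-limonene | CC1=CC[C@H](CC1)C(C)=C | starting material
2 | (4S)-limonene 1,2-oxide, (4S)-1-methyl-4-(prop-1-en-2-yl)-7-oxabicyclo[4.1.0]heptane, both epoxide diastereomers | CC12OC1C[C@H](CC2)C(C)=C | intermediate
3 | (1R,2R,4S)-1-methyl-4-(prop-1-en-2-yl)cyclohexane-1,2-diol | C[C@]1(O)[C@H](O)C[C@H](CC1)C(C)=C | intermediate
4 | (3S)-6-oxo-3-(prop-1-en-2-yl)heptanal | O=CC[C@H](CCC(C)=O)C(C)=C | intermediate
5 | SAMP, (S)-1-amino-2-(methoxymethyl)pyrrolidine | COC[C@@H]1CCCN1N | starting material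
6 | (2S)-2-(methoxymethyl)-N-[(1E,3S)-6-oxo-3-(prop-1-en-2-yl)heptylidene]pyrrolidin-1-amine | COC[C@@H]1CCCN1/N=C/C[C@H](CCC(C)=O)C(C)=C | intermediate
7 | (2S)-2-(methoxymethyl)-N-[(1E,3S)-6-methyl-3-(prop-1-en-2-yl)hept-6-enylidene]pyrrolidin-1-amine | COC[C@@H]1CCCN1/N=C/C[C@H](CCC(C)=C)C(C)=C | intermediate
8 | (R)-cyclohex-3-ene-1-carboxylic acid | OC(=O)[C@@H]1CCC=CC1 | starting material
9 | (1R,4R,5R)-4-iodo-6-oxabicyclo[3.2.1]octan-7-one | O=C1O[C@@H]2C[C@H]1CC[C@H]2I | intermediate
10 | ethyl (1R,3R,4R)-3-hydroxy-4-iodocyclohexane-1-carboxylate (formed as its sodium alkoxide) | CCOC(=O)[C@@H]1CC[C@@H](I)[C@H](O)C1 | intermediate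
11 | ethyl (1R,3R,6S)-7-oxabicyclo[4.1.0]heptane-3-carboxylate | CCOC(=O)[C@@H]1CC[C@@H]2O[C@@H]2C1 | intermediate
12 | ethyl (1R,3S,4S)-4-hydroxy-3-[(4-methylbenzenesulfonyl)oxy]cyclohexane-1-carboxylate | CCOC(=O)[C@@H]1CC[C@H](O)[C@@H](OS(=O)(=O)c2ccc(C)cc2)C1 | intermediate
13 | ethyl (1R,3S)-3-[(4-methylbenzenesulfonyl)oxy]-4-oxocyclohexane-1-carboxylate | CCOC(=O)[C@@H]1CCC(=O)[C@@H](OS(=O)(=O)c2ccc(C)cc2)C1 | intermediate
14 | ethyl (1R,3R)-3-bromo-4-oxocyclohexane-1-carboxylate | CCOC(=O)[C@@H]1CCC(=O)[C@H](Br)C1 | intermediate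
15 | ethyl (1R,3R,4S)-3-bromo-4-hydroxy-4-methylcyclohexane-1-carboxylate | CCOC(=O)[C@@H]1CC[C@](C)(O)[C@H](Br)C1 | intermediate
16 | ethyl (1R,3R,4S)-3-bromo-4-methyl-4-(triethylsilyloxy)cyclohexane-1-carboxylate | CCOC(=O)[C@@H]1CC[C@](C)(O[Si](CC)(CC)CC)[C@H](Br)C1 | intermediate
17 | 2-[(1R,3R,4S)-3-bromo-4-methyl-4-(triethylsilyloxy)cyclohexyl]-1,3-bis(trimethylsilyl)propan-2-ol | C[Si](C)(C)CC(O)(C[Si](C)(C)C)[C@@H]1CC[C@](C)(O[Si](CC)(CC)CC)[C@H](Br)C1 | intermediate
18 | {2-[(1R,3R,4S)-3-bromo-4-methyl-4-(triethylsilyloxy)cyclohexyl]prop-2-en-1-yl}trimethylsilane | C=C(C[Si](C)(C)C)[C@@H]1CC[C@](C)(O[Si](CC)(CC)CC)[C@H](Br)C1 | intermediate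
19 | (1R,3R,4S)-3-bromo-1-(3-bromoprop-1-en-2-yl)-4-methyl-4-(triethylsilyloxy)cyclohexane | C=C(CBr)[C@@H]1CC[C@](C)(O[Si](CC)(CC)CC)[C@H](Br)C1 | intermediate
20 | lithium azaenolate of 7, E(C=C) | [Li+].COC[C@@H]1CCCN1[N-]/C=C/[C@H](CCC(C)=C)C(C)=C | intermediate
21 | (2S)-N-[(1E,2R,3S)-2-{2-[(1R,3R,4S)-3-bromo-4-methyl-4-(triethylsilyloxy)cyclohexyl]prop-2-en-1-yl}-6-methyl-3-(prop-1-en-2-yl)hept-6-enylidene]-2-(methoxymethyl)pyrrolidin-1-amine | COC[C@@H]1CCCN1/N=C/[C@H](CC(=C)[C@@H]2CC[C@](C)(O[Si](CC)(CC)CC)[C@H](Br)C2)[C@H](CCC(C)=C)C(C)=C | intermediate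
22 | (2R,3S)-2-{2-[(1R,3R,4S)-3-bromo-4-methyl-4-(triethylsilyloxy)cyclohexyl]prop-2-en-1-yl}-6-methyl-3-(prop-1-en-2-yl)hept-6-enal | O=C[C@H](CC(=C)[C@@H]1CC[C@](C)(O[Si](CC)(CC)CC)[C@H](Br)C1)[C@H](CCC(C)=C)C(C)=C | intermediate
23 | (3S,4S)-3-{2-[(1R,3R,4S)-3-bromo-4-methyl-4-(triethylsilyloxy)cyclohexyl]prop-2-en-1-yl}-7-methyl-4-(prop-1-en-2-yl)octa-1,7-diene | C=C(C[C@@H](C=C)[C@@H](C(C)=C)CCC(C)=C)[C@@H]1CC[C@](C)(O[Si](CC)(CC)CC)[C@H](Br)C1 | intermediate
24 | (3S,4S)-3-{2-[(1R,3R,4S)-3-bromo-4-methyl-4-(triethylsilyloxy)cyclohexyl]prop-2-en-1-yl}-1-methyl-4-(prop-1-en-2-yl)cyclohex-1-ene | C=C(C[C@@H]1[C@@H](C(C)=C)CCC(C)=C1)[C@@H]1CC[C@](C)(O[Si](CC)(CC)CC)[C@H](Br)C1 | intermediate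
25 | (3S,4S)-3-{2-[(1R,3R,4S)-3-bromo-4-hydroxy-4-methylcyclohexyl]prop-2-en-1-yl}-1-methyl-4-(prop-1-en-2-yl)cyclohex-1-ene | C=C(C[C@@H]1[C@@H](C(C)=C)CCC(C)=C1)[C@@H]1CC[C@](C)(O)[C@H](Br)C1 | intermediate
26 | CNP0213097.1, (1S,2R,4R)-2-bromo-1-methyl-4-{3-[(1R,2R,3S,6S)-6-methyl-3-(prop-1-en-2-yl)-7-oxabicyclo[4.1.0]heptan-2-yl]prop-1-en-2-yl}cyclohexan-1-ol | C=C(C[C@@H]1[C@@H](C(=C)C)CC[C@]2(C)O[C@H]12)[C@@H]1CC[C@](C)(O)[C@H](Br)C1 | target

## Step count and risks

Total step count: 19. Longest linear sequence: 15 steps (8 to 26 through steps 5–19); the limonene branch (steps 1–4) joins at step 14.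

Steps most likely to fail:

Step 9. The bromide that is set free or left over may exchange with the product bromide, so the configuration at C-r drifts toward the trans isomer. The fallback accepts this and filters after the Grignard step. It sets out from 15, obtained as a mixture with the diastereomer that arises from the epimerised ketone. The mixture is treated with catalytic NaH in THF at 0 °C. Only 15 has the tertiary hydroxyl 1,4-cis to the ester and can close to (1S,4R,6R)-6-bromo-1-methyl-2-oxabicyclo[2.2.2]octan-3-one F1, which is separated from the unchanged diastereomeric hydroxy ester. The lactone is then treated with Me3SiCH2MgCl/CeCl3 to give 2-[(1R,3R,4S)-3-bromo-4-hydroxy-4-methylcyclohexyl]-1,3-bis(trimethylsilyl)propan-2-ol F2. Silica gel converts this into the allylsilane alcohol (1S,2R,4R)-2-bromo-1-methyl-4-[3-(trimethylsilyl)prop-1-en-2-yl]cyclohexan-1-ol F3, and silylation with Et3SiOTf/2,6-lutidine brings the material back to the route at 18.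

Step 15. Hydrolysis of the hindered aldehyde hydrazone may stall, or the α-stereocentre C-a may epimerise during prolonged exposure to the copper salt. The fallback sets out from 21 and replaces hydrolysis by oxidative N–N cleavage. Magnesium bis(monoperoxyphthalate) hexahydrate (limited excess) in MeOH/pH 7 buffer at 0 °C should oxidise the pyrrolidine nitrogen much faster than it epoxidises the 1,1-disubstituted alkenes. Syn elimination then gives the nitrile (2R,3S)-2-{2-[(1R,3R,4S)-3-bromo-4-methyl-4-(triethylsilyloxy)cyclohexyl]prop-2-en-1-yl}-6-methyl-3-(prop-1-en-2-yl)hept-6-enenitrile F4. Reduction with iBu2AlH at −78 °C and mild hydrolysis of the imine returns to the route at aldehyde 22.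

Step 19. Facial selectivity may be poor if the substrate bias of the C-a side chain opposes the catalyst. The fallback sets out from 25 and gives up facial control. Dimethyldioxirane (1.0 equiv) in acetone at −20 °C should epoxidise the trisubstituted alkene from both faces. Compound 26 is separated by chromatography from the diastereomer with the oxirane anti to C-y, (1S,2R,4R)-2-bromo-1-methyl-4-{3-[(1S,2R,3S,6R)-6-methyl-3-(prop-1-en-2-yl)-7-oxabicyclo[4.1.0]heptan-2-yl]prop-1-en-2-yl}cyclohexan-1-ol F5. F5 is deoxygenated stereospecifically with Ph3P=Se and trifluoroacetic acid back to 25 and recycled, so the fallback ends at 26.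

Further compounds
F1 | step 9 | (1S,4R,6R)-6-bromo-1-methyl-2-oxabicyclo[2.2.2]octan-3-one | O=C1O[C@@]2(C)CC[C@@H]1C[C@H]2Br
F2 | step 9 | 2-[(1R,3R,4S)-3-bromo-4-hydroxy-4-methylcyclohexyl]-1,3-bis(trimethylsilyl)propan-2-ol | C[Si](C)(C)CC(O)(C[Si](C)(C)C)[C@@H]1CC[C@](C)(O)[C@H](Br)C1
F3 | step 9 | (1S,2R,4R)-2-bromo-1-methyl-4-[3-(trimethylsilyl)prop-1-en-2-yl]cyclohexan-1-ol | C=C(C[Si](C)(C)C)[C@@H]1CC[C@](C)(O)[C@H](Br)C1
F4 | step 15 | (2R,3S)-2-{2-[(1R,3R,4S)-3-bromo-4-methyl-4-(triethylsilyloxy)cyclohexyl]prop-2-en-1-yl}-6-methyl-3-(prop-1-en-2-yl)hept-6-enenitrile | N#C[C@H](CC(=C)[C@@H]1CC[C@](C)(O[Si](CC)(CC)CC)[C@H](Br)C1)[C@H](CCC(C)=C)C(C)=C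
F5 | step 19 | (1S,2R,4R)-2-bromo-1-methyl-4-{3-[(1S,2R,3S,6R)-6-methyl-3-(prop-1-en-2-yl)-7-oxabicyclo[4.1.0]heptan-2-yl]prop-1-en-2-yl}cyclohexan-1-ol | C=C(C[C@@H]1[C@@H](C(=C)C)CC[C@@]2(C)O[C@@H]12)[C@@H]1CC[C@](C)(O)[C@H](Br)C1
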